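More Z than X does not promise full conversion to L. Friday's flask held 0.83 M of Z on 0.50 M of X, yet L stands at 66.5% after 20.0 h, with X at 0.1%.

| flask | X | Z | temperature | remark | time |
|---|---|---|---|---|---|
| Saturday's | 0.50 M | 0.23 M | 0 °C | run made earlier |  |
| Friday's | 0.50 M | 0.83 M | 40 °C | run made earlier |  |
| Wednesday's | 0.50 M | 2.2 M | 0 °C | run made earlier |  |
| Tuesday's | 0.24 M | 0.75 M | 40 °C | run made earlier |  |
| epsilon | 0.12 M | 0.500 M | 35 °C |  | 25 h |
| alpha | 0.12 M | 1.50 M | 5 °C |  | 25 h |
| beta | 0.50 M | 3.00 M | 35 °C |  | 25 h |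
| theta | 0.50 M | 2.50 M | 20 °C |  | 25 h |
| gamma | 0.50 M | 0.750 M | 35 °C |  | 25 h |
| zeta | 0.12 M | 0.200 M | 75 °C |  | 25 h |

| run | time / h | L / % | X / % |
|---|---|---|---|
| Saturday's | 8.00 | 0.2 | 93.1 |
| Saturday's | 25.0 | 1.0 | 80.9 |
| Saturday's | 50.0 | 4.2 | 64.2 |
| Saturday's | 72.0 | 6.9 | 53.4 |
| Saturday's | 120 | 12.3 | 34.8 |
| Friday's | 1.33 | 53.9 | 2.6 |
| Friday's | 2.50 | 63.8 | 0.6 |
| Friday's | 5.00 | 66.2 | 0 |
| Friday's | 10.0 | 66.3 | 0.4 |
| Friday's | 20.0 | 66.5 | 0.1 |
| Wednesday's | 8.00 | 1.2 | 93.3 |
| Wednesday's | 15.0 | 3.5 | 87.9 |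
| Wednesday's | 30.0 | 11.2 | 76.6 |
| Wednesday's | 60.0 | 26.6 | 59.4 |
| Wednesday's | 120 | 51.6 | 34.9 |
| Tuesday's | 1.50 | 60.2 | 1.7 |
| Tuesday's | 4.00 | 73.4 | 0 |
| Tuesday's | 8.00 | 74.7 | 0 |
| Tuesday's | 12.0 | 75.0 | 0 |
| Tuesday's | 20.0 | 74.2 | 0.1 |

(standard deviation of a reading: 0.3 percentage points)

- the analysis behind the earlier runs scatters by 0.3 percentage points, standard deviation
- reactions considered so far: X -> J; Z -> G; Z + J -> L

- ranking by amount of L, in percent of the X charged, from high to low, at 25 h (epsilon / alpha / beta / theta / gamma / zeta)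
- the amount of L, in percent of the X charged of the flask you put first, at 25 h
- the amount of L, in percent of the X charged of the flask you put last, at 25 h

I build beta, the flask with the richest charge of Z, one step at a time. With X -> J and Z + J -> L alone, each J takes one Z, and beta has 6.00 Z per X, so L reaches 100%.

Now I add Z -> G. Let kG be its rate constant and kL that of Z + J -> L. Z appears in both rates, so their ratio depends on J alone. Let a be the X charged, z the Z charged and j the J left when Z ends. Adding up the two uses of Z gives z = (a − j) + S ln(a/j), where S = kG/kL; S is the inverse of a selectivity factor. I set Z to zero on Friday's plateau and get S, the level of J at which Z goes equally to both uses, 0.455 M. Tuesday's plateau gives 0.411 M.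

The last step is the delay in X -> J. My equation takes X as J from the start, but Friday's flask still shows X at 2.6% after 1.33 h. So S is a working figure with that delay folded in, and the gap between the two readings is its uncertainty. I carry Friday's value, from the same charge of X as beta, unchanged to 35 °C.

In beta, j is a small correction, so I drop it from the bracket: j/a = exp(−(z − a)/S). That leaves 0.410% as J, and L comes to 99.6%.

For the order and the last flask I lean on the forecast, which ranks beta > theta > epsilon > gamma > zeta > alpha, puts alpha at 20%, and gives beta 97% on the grounds “large Z excess, about 97%”, a little below my figure.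

The flasks give beta > theta > epsilon > gamma > zeta > alpha, with beta at 99.3% and alpha at 19.5%.

    X → J (k = 0.0252 /min, Ea = 103 kJ/mol)
    Z → G (k = 0.00695 /min, Ea = 88.0 kJ/mol)
    Z + J → L (k = 0.0244 /M/min, Ea = 82.0 kJ/mol)
    (constants at 35 °C)

In beta, as charged, J has a half-life of 0.16 h by Z + J -> L, while Z has one of 1.7 h by Z -> G, about ten times longer. Beta ends with 0.717% of J, where I reckoned 0.410%. A neighbour of beta charged with 2.0 M of X has 1.50 equiv of Z. There j is no small correction, so I keep it in the bracket and solve by repeated substitution: the same S leaves 7.90% as J, so L at 92.1%. The simulation gives 86.3%, with 13.7% of J.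

(The runs are calculated with constants of no real substance; scatter was added.)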